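**Retrosynthetic overview**
- The target comes from global O-debenzylation of a tri-O-benzyl diol, which comes from reductive removal of an oxazolidinone auxiliary from an anti-aldol adduct.
- Key C–C bond (carbinol carbon to the diaryl-methine carbon of the 1,3-diol side chain): intermolecular Mg-catalysed Evans anti-aldol between an N-arylacetyl oxazolidinone that already carries the complete lactone and O-benzylvanillin.
- The arylacetyl unit comes from Pd-catalysed α-arylation of an aryl bromide (bromine from 5-bromovanillin) with a tert-butyl acetate zinc enolate.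
- The trans-dibenzylbutyrolactone comes from anti-alkylation of an (R)-β-arylmethyl-γ-butyrolactone with O-benzylvanillyl bromide; that lactone comes from Evans alkylation of a pent-4-enoyl imide with the benzylic bromide, LiBH4 reduction, alkene cleavage and lactol oxidation.
- Ring order: all arenes are bought; the γ-butyrolactone is the only ring made (lactol, then lactone), before the side chain is built.

Assumption: the SMILES is taken as drawn, i.e. a (3R,4R)-trans lactone and a (1R,2R) 1,3-diol side chain, which is an anti relationship in aldol terms.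

**Step 1**
Reactants: 1 5-bromovanillin (3-bromo-4-hydroxy-5-methoxybenzaldehyde)
Product: 2 4-(benzyloxy)-3-bromo-5-methoxybenzaldehyde
Conditions: BnBr, K2CO3, DMF, 60 °C
Reagents that add atoms: benzyl bromide, BrCc1ccccc1
Why: Williamson ether synthesis (SN2 on the phenoxide); benzyl survives every later base, hydride, acid and Pd(0) step and all benzyl ethers leave together at the end.

**Step 2**
Reactants: 2 4-(benzyloxy)-3-bromo-5-methoxybenzaldehyde
Product: 3 [4-(benzyloxy)-3-bromo-5-methoxyphenyl]methanol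
Conditions: NaBH4, MeOH/THF, 0 °C
Reagents that add atoms: none
Why: Borohydride reduction of an aryl aldehyde; nothing else in 2 is reducible.

**Step 3**
Reactants: 3 [4-(benzyloxy)-3-bromo-5-methoxyphenyl]methanol
Product: 4 2-(benzyloxy)-1-bromo-5-(bromomethyl)-3-methoxybenzene
Conditions: PBr3, CH2Cl2, 0 °C
Reagents that add atoms: phosphorus tribromide, BrP(Br)Br
Why: SN2 bromination of an electron-rich benzylic alcohol through its phosphite ester; the aryl bromide and ethers are inert.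

**Step 4**
Reactants: 5 (R)-4-benzyl-1,3-oxazolidin-2-one; 6 pent-4-enoyl chloride
Product: 7 (4R)-4-benzyl-3-(pent-4-enoyl)-1,3-oxazolidin-2-one
Conditions: Et3N, DMAP (cat.), CH2Cl2, 0 °C → rt
Reagents that add atoms: none
Why: DMAP-catalysed N-acylation of the oxazolidinone by the acid chloride; no stereocentre is touched.

**Step 5**
Reactants: 7 (4R)-4-benzyl-3-(pent-4-enoyl)-1,3-oxazolidin-2-one; 4 2-(benzyloxy)-1-bromo-5-(bromomethyl)-3-methoxybenzene
Product: 9 (4R)-4-benzyl-3-[(2S)-2-{[4-(benzyloxy)-3-bromo-5-methoxyphenyl]methyl}pent-4-enoyl]-1,3-oxazolidin-2-one, via sodium (Z)-enolate 8 (not isolated)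
Conditions: NaHMDS, THF, −78 °C, 45 min; then 4, −78 → −30 °C
Reagents that add atoms: none
Why: Evans asymmetric alkylation; the chelated (Z)-sodium enolate is benzylated on the face away from the C4 benzyl group, so the (R)-auxiliary gives the (2S) centre, which becomes the (R)-configured lactone C4.

**Step 6**
Reactants: 9 (4R)-4-benzyl-3-[(2S)-2-{[4-(benzyloxy)-3-bromo-5-methoxyphenyl]methyl}pent-4-enoyl]-1,3-oxazolidin-2-one
Product: 10 (2S)-2-{[4-(benzyloxy)-3-bromo-5-methoxyphenyl]methyl}pent-4-en-1-ol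
Conditions: LiBH4, MeOH (1.1 equiv), THF, 0 °C
Reagents that add atoms: none
Why: Reductive removal of the Evans auxiliary (hydride attack on the Li-activated exocyclic imide carbonyl) without epimerisation; 5 is recovered.

**Step 7**
Reactants: 10 (2S)-2-{[4-(benzyloxy)-3-bromo-5-methoxyphenyl]methyl}pent-4-en-1-ol
Product: 13 (4R)-4-{[4-(benzyloxy)-3-bromo-5-methoxyphenyl]methyl}oxolan-2-ol (anomer mixture), via triol 11 (not isolated), via hydroxy aldehyde 12 (not isolated)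
Conditions: OsO4 (2 mol%), NaIO4, 2,6-lutidine, dioxane/H2O (3:1), rt
Reagents that add atoms: osmium tetroxide, O=[Os](=O)(=O)=O (delivers the new oxygen; re-oxidised by sodium periodate, [Na+].[O-][I](=O)(=O)=O)
Why: Lemieux–Johnson oxidative cleavage (dihydroxylation, then periodate glycol cleavage), used instead of ozone to spare the electron-rich arene; the γ-hydroxy aldehyde closes spontaneously to the five-membered lactol.

**Step 8**
Reactants: 13 (4R)-4-{[4-(benzyloxy)-3-bromo-5-methoxyphenyl]methyl}oxolan-2-ol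
Product: 14 (4R)-4-{[4-(benzyloxy)-3-bromo-5-methoxyphenyl]methyl}oxolan-2-one
Conditions: TPAP (5 mol%), NMO, 4 Å MS, CH2Cl2, rt
Reagents that add atoms: none
Why: Ley–Griffith oxidation of a lactol to the γ-lactone; the stereocentre is β to the carbonyl and cannot epimerise.

**Step 9**
Reactants: 15 [4-(benzyloxy)-3-methoxyphenyl]methanol
Product: 16 1-(benzyloxy)-4-(bromomethyl)-2-methoxybenzene
Conditions: PBr3, Et2O, 0 °C
Reagents that add atoms: phosphorus tribromide, BrP(Br)Br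
Why: SN2 bromination of a benzylic alcohol via its phosphite ester; used directly because the bromide is reactive.

**Step 10**
Reactants: 14 (4R)-4-{[4-(benzyloxy)-3-bromo-5-methoxyphenyl]methyl}oxolan-2-one; 16 1-(benzyloxy)-4-(bromomethyl)-2-methoxybenzene
Product: 18 (3R,4R)-4-{[4-(benzyloxy)-3-bromo-5-methoxyphenyl]methyl}-3-{[4-(benzyloxy)-3-methoxyphenyl]methyl}oxolan-2-one, via lithium enolate 17 (not isolated)
Conditions: LiHMDS, THF, −78 °C; then 16, DMPU, −78 → −30 °C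
Reagents that add atoms: none
Why: Kinetic enolate alkylation of a β-substituted γ-butyrolactone; the bromide enters anti to the C4 substituent and gives the trans-(3R,4R) lactone (also the thermodynamic isomer), and the aryl bromide is inert to the amide base.

**Step 11**
Reactants: 18 (3R,4R)-4-{[4-(benzyloxy)-3-bromo-5-methoxyphenyl]methyl}-3-{[4-(benzyloxy)-3-methoxyphenyl]methyl}oxolan-2-one; 19 tert-butyl bromoacetate
Product: 21 tert-butyl 2-[2-(benzyloxy)-5-{[(3R,4R)-4-{[4-(benzyloxy)-3-methoxyphenyl]methyl}-5-oxooxolan-3-yl]methyl}-3-methoxyphenyl]acetate, via Reformatsky reagent 20 (not isolated)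
Conditions: Zn dust (TMSCl-activated), 19, THF, rt; then 18, Pd(dba)2 (3 mol%), Q-Phos (3 mol%), THF, rt → 45 °C
Reagents that add atoms: none
Why: Pd-catalysed α-arylation of an ester zinc enolate (Reformatsky reagent in a Negishi-type coupling); the weakly basic zinc enolate tolerates the lactone and does not epimerise C3, and the acidic arylacetate is introduced only after the last strong-base step.

**Step 12**
Reactants: 21 tert-butyl 2-[2-(benzyloxy)-5-{[(3R,4R)-4-{[4-(benzyloxy)-3-methoxyphenyl]methyl}-5-oxooxolan-3-yl]methyl}-3-methoxyphenyl]acetate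
Product: 22 2-[2-(benzyloxy)-5-{[(3R,4R)-4-{[4-(benzyloxy)-3-methoxyphenyl]methyl}-5-oxooxolan-3-yl]methyl}-3-methoxyphenyl]acetic acid
Conditions: TFA/CH2Cl2 (1:4), 0 °C → rt
Reagents that add atoms: none
Why: Acidolysis of a tert-butyl ester (loss of the tert-butyl cation as isobutene); lactone and aryl benzyl ethers are stable to TFA at room temperature.

**Step 13**
Reactants: 22 2-[2-(benzyloxy)-5-{[(3R,4R)-4-{[4-(benzyloxy)-3-methoxyphenyl]methyl}-5-oxooxolan-3-yl]methyl}-3-methoxyphenyl]acetic acid; 5 (R)-4-benzyl-1,3-oxazolidin-2-one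
Product: 24 (4R)-4-benzyl-3-{2-[2-(benzyloxy)-5-{[(3R,4R)-4-{[4-(benzyloxy)-3-methoxyphenyl]methyl}-5-oxooxolan-3-yl]methyl}-3-methoxyphenyl]acetyl}-1,3-oxazolidin-2-one, via mixed pivalic anhydride 23 (not isolated)
Conditions: PivCl, Et3N, THF, −20 °C; then 5, LiCl, −20 °C → rt
Reagents that add atoms: none
Why: Mixed-anhydride N-acylation of the oxazolidinone under LiCl/Et3N conditions; no strong base is present, so the lactone α-centre is not deprotonated.

**Step 14**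
Reactants: 24 (4R)-4-benzyl-3-{2-[2-(benzyloxy)-5-{[(3R,4R)-4-{[4-(benzyloxy)-3-methoxyphenyl]methyl}-5-oxooxolan-3-yl]methyl}-3-methoxyphenyl]acetyl}-1,3-oxazolidin-2-one; 25 4-(benzyloxy)-3-methoxybenzaldehyde
Product: 27 (4R)-4-benzyl-3-[(2S,3R)-2-[2-(benzyloxy)-5-{[(3R,4R)-4-{[4-(benzyloxy)-3-methoxyphenyl]methyl}-5-oxooxolan-3-yl]methyl}-3-methoxyphenyl]-3-[4-(benzyloxy)-3-methoxyphenyl]-3-hydroxypropanoyl]-1,3-oxazolidin-2-one, via TMS ether 26 (not isolated)
Conditions: MgCl2 (20 mol%), Et3N, TMSCl, EtOAc, rt, 24–36 h; then 1 M HCl/THF (1:5), rt, 20 min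
Reagents that add atoms: none
Why: Evans magnesium-halide-catalysed direct anti-aldol; soft enolisation gives the chelated (Z)-Mg enolate, which adds to the non-enolisable aldehyde through a boat-like closed transition state on the face away from the auxiliary benzyl group, so the (R)-auxiliary gives the (2S,3R)-anti adduct, while TMSCl traps the aldolate (turnover, no retro-aldol) and Et3N does not enolise the lactone.

**Step 15**
Reactants: 27 the (2S,3R)-anti aldol adduct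
Product: 28 (3R,4R)-4-({4-(benzyloxy)-3-[(1R,2R)-1-[4-(benzyloxy)-3-methoxyphenyl]-1,3-dihydroxypropan-2-yl]-5-methoxyphenyl}methyl)-3-{[4-(benzyloxy)-3-methoxyphenyl]methyl}oxolan-2-one
Conditions: NaBH4, THF/H2O (4:1), 0 °C → rt
Reagents that add atoms: none
Why: Reductive cleavage of the N-acyl oxazolidinone; the activated, hydroxyl-assisted imide carbonyl is reduced much faster by NaBH4 than the γ-lactone, neither new stereocentre is touched (the CIP label of C2 changes only because C=O becomes CH2OH) and 5 is recovered.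

**Step 16**
Reactants: 28 the tri-O-benzyl diol
Product: 29 (3R,4R)-4-({3-[(1R,2R)-1,3-dihydroxy-1-(4-hydroxy-3-methoxyphenyl)propan-2-yl]-4-hydroxy-5-methoxyphenyl}methyl)-3-[(4-hydroxy-3-methoxyphenyl)methyl]oxolan-2-one
Conditions: H2 (1 atm), 10% Pd/C, EtOAc/EtOH, rt, stopped at full conversion
Reagents that add atoms: none
Why: Catalytic hydrogenolysis of three aryl benzyl ethers under neutral conditions; with short reaction time the secondary benzylic alcohol and the lactone are retained and no stereocentre is affected.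

**Compound list**
1 | 5-bromovanillin | O=Cc1cc(Br)c(O)c(OC)c1 | starting material
2 | 4-(benzyloxy)-3-bromo-5-methoxybenzaldehyde | O=Cc1cc(Br)c(OCc2ccccc2)c(OC)c1 | intermediate
3 | [4-(benzyloxy)-3-bromo-5-methoxyphenyl]methanol | OCc1cc(Br)c(OCc2ccccc2)c(OC)c1 | intermediate
4 | 2-(benzyloxy)-1-bromo-5-(bromomethyl)-3-methoxybenzene | BrCc1cc(Br)c(OCc2ccccc2)c(OC)c1 | intermediate
5 | (R)-4-benzyl-1,3-oxazolidin-2-one | O=C1N[C@H](Cc2ccccc2)CO1 | starting material
6 | pent-4-enoyl chloride | C=CCCC(Cl)=O | starting material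
7 | (4R)-4-benzyl-3-(pent-4-enoyl)-1,3-oxazolidin-2-one | C=CCCC(=O)N1[C@H](Cc2ccccc2)COC1=O | intermediate
8 | sodium (Z)-enolate of 7 (formed in situ) | [Na+].[O-]/C(=C\CC=C)N1[C@H](Cc2ccccc2)COC1=O | intermediate
9 | (4R)-4-benzyl-3-[(2S)-2-{[4-(benzyloxy)-3-bromo-5-methoxyphenyl]methyl}pent-4-enoyl]-1,3-oxazolidin-2-one | C=CC[C@@H](Cc1cc(Br)c(OCc2ccccc2)c(OC)c1)C(=O)N1[C@H](Cc2ccccc2)COC1=O | intermediate
10 | (2S)-2-{[4-(benzyloxy)-3-bromo-5-methoxyphenyl]methyl}pent-4-en-1-ol | C=CC[C@H](CO)Cc1cc(Br)c(OCc2ccccc2)c(OC)c1 | intermediate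
11 | (4R)-4-{[4-(benzyloxy)-3-bromo-5-methoxyphenyl]methyl}pentane-1,2,5-triol, C2 epimers (formed in situ) | OCC(O)C[C@H](CO)Cc1cc(Br)c(OCc2ccccc2)c(OC)c1 | intermediate
12 | (3R)-3-{[4-(benzyloxy)-3-bromo-5-methoxyphenyl]methyl}-4-hydroxybutanal (formed in situ) | O=CC[C@H](CO)Cc1cc(Br)c(OCc2ccccc2)c(OC)c1 | intermediate
13 | (4R)-4-{[4-(benzyloxy)-3-bromo-5-methoxyphenyl]methyl}oxolan-2-ol, anomer mixture | OC1C[C@@H](Cc2cc(Br)c(OCc3ccccc3)c(OC)c2)CO1 | intermediate
14 | (4R)-4-{[4-(benzyloxy)-3-bromo-5-methoxyphenyl]methyl}oxolan-2-one | O=C1C[C@@H](Cc2cc(Br)c(OCc3ccccc3)c(OC)c2)CO1 | intermediate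
15 | [4-(benzyloxy)-3-methoxyphenyl]methanol | OCc1ccc(OCc2ccccc2)c(OC)c1 | starting material
16 | 1-(benzyloxy)-4-(bromomethyl)-2-methoxybenzene | BrCc1ccc(OCc2ccccc2)c(OC)c1 | intermediate
17 | lithium enolate of 14 (formed in situ) | [Li+].[O-]C1=C[C@@H](Cc2cc(Br)c(OCc3ccccc3)c(OC)c2)CO1 | intermediate
18 | (3R,4R)-4-{[4-(benzyloxy)-3-bromo-5-methoxyphenyl]methyl}-3-{[4-(benzyloxy)-3-methoxyphenyl]methyl}oxolan-2-one | COc1cc(C[C@H]2C(=O)OC[C@@H]2Cc2cc(OC)c(OCc3ccccc3)c(Br)c2)ccc1OCc1ccccc1 | intermediate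
19 | tert-butyl bromoacetate | BrCC(=O)OC(C)(C)C | starting material
20 | (2-tert-butoxy-2-oxoethyl)zinc bromide (formed in situ) | CC(C)(C)OC(=O)C[Zn]Br | intermediate
21 | tert-butyl 2-[2-(benzyloxy)-5-{[(3R,4R)-4-{[4-(benzyloxy)-3-methoxyphenyl]methyl}-5-oxooxolan-3-yl]methyl}-3-methoxyphenyl]acetate | COc1cc(C[C@H]2C(=O)OC[C@@H]2Cc2cc(OC)c(OCc3ccccc3)c(CC(=O)OC(C)(C)C)c2)ccc1OCc1ccccc1 | intermediate
22 | 2-[2-(benzyloxy)-5-{[(3R,4R)-4-{[4-(benzyloxy)-3-methoxyphenyl]methyl}-5-oxooxolan-3-yl]methyl}-3-methoxyphenyl]acetic acid | COc1cc(C[C@H]2C(=O)OC[C@@H]2Cc2cc(OC)c(OCc3ccccc3)c(CC(=O)O)c2)ccc1OCc1ccccc1 | intermediate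
23 | mixed pivalic anhydride of 22 (formed in situ) | COc1cc(C[C@H]2C(=O)OC[C@@H]2Cc2cc(OC)c(OCc3ccccc3)c(CC(=O)OC(=O)C(C)(C)C)c2)ccc1OCc1ccccc1 | intermediate
24 | (4R)-4-benzyl-3-{2-[2-(benzyloxy)-5-{[(3R,4R)-4-{[4-(benzyloxy)-3-methoxyphenyl]methyl}-5-oxooxolan-3-yl]methyl}-3-methoxyphenyl]acetyl}-1,3-oxazolidin-2-one | COc1cc(C[C@H]2C(=O)OC[C@@H]2Cc2cc(OC)c(OCc3ccccc3)c(CC(=O)N3[C@H](Cc4ccccc4)COC3=O)c2)ccc1OCc1ccccc1 | intermediate
25 | 4-(benzyloxy)-3-methoxybenzaldehyde (O-benzylvanillin) | O=Cc1ccc(OCc2ccccc2)c(OC)c1 | starting material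
26 | O-trimethylsilyl ether of the (2S,3R)-anti aldol adduct 27 (formed in situ) | COc1cc(C[C@H]2C(=O)OC[C@@H]2Cc2cc(OC)c(OCc3ccccc3)c([C@H](C(=O)N3[C@H](Cc4ccccc4)COC3=O)[C@@H](O[Si](C)(C)C)c3ccc(OCc4ccccc4)c(OC)c3)c2)ccc1OCc1ccccc1 | intermediate
27 | (4R)-4-benzyl-3-[(2S,3R)-2-[2-(benzyloxy)-5-{[(3R,4R)-4-{[4-(benzyloxy)-3-methoxyphenyl]methyl}-5-oxooxolan-3-yl]methyl}-3-methoxyphenyl]-3-[4-(benzyloxy)-3-methoxyphenyl]-3-hydroxypropanoyl]-1,3-oxazolidin-2-one | COc1cc(C[C@H]2C(=O)OC[C@@H]2Cc2cc(OC)c(OCc3ccccc3)c([C@H](C(=O)N3[C@H](Cc4ccccc4)COC3=O)[C@@H](O)c3ccc(OCc4ccccc4)c(OC)c3)c2)ccc1OCc1ccccc1 | intermediate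
28 | (3R,4R)-4-({4-(benzyloxy)-3-[(1R,2R)-1-[4-(benzyloxy)-3-methoxyphenyl]-1,3-dihydroxypropan-2-yl]-5-methoxyphenyl}methyl)-3-{[4-(benzyloxy)-3-methoxyphenyl]methyl}oxolan-2-one | COc1cc(C[C@H]2C(=O)OC[C@@H]2Cc2cc(OC)c(OCc3ccccc3)c([C@H](CO)[C@@H](O)c3ccc(OCc4ccccc4)c(OC)c3)c2)ccc1OCc1ccccc1 | intermediate
29 | (3R,4R)-4-({3-[(1R,2R)-1,3-dihydroxy-1-(4-hydroxy-3-methoxyphenyl)propan-2-yl]-4-hydroxy-5-methoxyphenyl}methyl)-3-[(4-hydroxy-3-methoxyphenyl)methyl]oxolan-2-one | COc1cc(C[C@H]2C(=O)OC[C@@H]2Cc2cc(OC)c(O)c([C@H](CO)[C@@H](O)c3ccc(O)c(OC)c3)c2)ccc1O | target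

**Step count**
Total steps: 16. Longest linear sequence: 14 (steps 1, 2, 3, 5, 6, 7, 8, 10, 11, 12, 13, 14, 15, 16, from 5-bromovanillin).

**Three steps most likely to fail**

Step 14 (anti-aldol). The imide is hindered and ortho-alkoxy-substituted, and both the level and the sense of induction rest on the chelated-enolate model, so this is the least certain step. The fallback replaces the aldol by a carbonyl allylation and sets out from aryl bromide 18. Stille coupling with (E)-3-(tributylstannyl)prop-2-en-1-ol (Pd(PPh3)4, CuI, DMF, 80 °C) gives the (E)-cinnamyl alcohol F1. Pd-catalysed borylation of the allylic alcohol with B2pin2 ([Pd(MeCN)4](BF4)2, DMSO/MeOH) gives the (E)-allylboronate F2. (R)-TRIP-catalysed allylboration of aldehyde 25 (toluene, −30 °C) gives the anti homoallylic alcohol F3; the (E)-boronate in a closed chair transition state gives anti, and Re-face addition gives the (1R) carbinol. Lemieux–Johnson cleavage of the vinyl group (OsO4 cat., NaIO4, 2,6-lutidine) gives the β-hydroxy aldehyde F4, which is reduced at once with NaBH4 (MeOH, 0 °C) to diol 28, where the route is rejoined.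

Step 15 (imide reduction beside the lactone). If the lactone is attacked, the fallback sets out from aldol adduct 27. LiOH/H2O2 (THF/H2O, 0 °C) cleaves the auxiliary to the β-hydroxy acid F5; any opened lactone recloses on acidification and the auxiliary is recovered. BH3·SMe2 (THF, 0 °C) then reduces the free carboxylic acid chemoselectively in the presence of the lactone and gives diol 28.

Step 11 (α-arylation on an electron-rich, ortho-alkoxy aryl bromide). The fallback sets out from aryl bromide 18. Stille allylation with allyltributylstannane (Pd(PPh3)4, toluene, 100 °C) gives the allyl arene F6. Lemieux–Johnson cleavage gives the arylacetaldehyde F7, and Pinnick oxidation (NaClO2, NaH2PO4, 2-methyl-2-butene, t-BuOH/H2O) gives acid 22, where the route is rejoined.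

**Further compounds**
F1 | step 14 | (3R,4R)-4-({4-(benzyloxy)-3-[(1E)-3-hydroxyprop-1-en-1-yl]-5-methoxyphenyl}methyl)-3-{[4-(benzyloxy)-3-methoxyphenyl]methyl}oxolan-2-one | COc1cc(C[C@H]2C(=O)OC[C@@H]2Cc2cc(OC)c(OCc3ccccc3)c(/C=C/CO)c2)ccc1OCc1ccccc1
F2 | step 14 | (3R,4R)-4-({4-(benzyloxy)-3-methoxy-5-[(1E)-3-(4,4,5,5-tetramethyl-1,3,2-dioxaborolan-2-yl)prop-1-en-1-yl]phenyl}methyl)-3-{[4-(benzyloxy)-3-methoxyphenyl]methyl}oxolan-2-one | COc1cc(C[C@H]2C(=O)OC[C@@H]2Cc2cc(OC)c(OCc3ccccc3)c(/C=C/CB3OC(C)(C)C(C)(C)O3)c2)ccc1OCc1ccccc1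
F3 | step 14 | (3R,4R)-4-({4-(benzyloxy)-3-[(1R,2S)-1-[4-(benzyloxy)-3-methoxyphenyl]-1-hydroxybut-3-en-2-yl]-5-methoxyphenyl}methyl)-3-{[4-(benzyloxy)-3-methoxyphenyl]methyl}oxolan-2-one | COc1cc(C[C@H]2C(=O)OC[C@@H]2Cc2cc(OC)c(OCc3ccccc3)c([C@H](C=C)[C@@H](O)c3ccc(OCc4ccccc4)c(OC)c3)c2)ccc1OCc1ccccc1
F4 | step 14 | (2S,3R)-2-[2-(benzyloxy)-5-{[(3R,4R)-4-{[4-(benzyloxy)-3-methoxyphenyl]methyl}-5-oxooxolan-3-yl]methyl}-3-methoxyphenyl]-3-[4-(benzyloxy)-3-methoxyphenyl]-3-hydroxypropanal | COc1cc(C[C@H]2C(=O)OC[C@@H]2Cc2cc(OC)c(OCc3ccccc3)c([C@H](C=O)[C@@H](O)c3ccc(OCc4ccccc4)c(OC)c3)c2)ccc1OCc1ccccc1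
F5 | step 15 | (2S,3R)-2-[2-(benzyloxy)-5-{[(3R,4R)-4-{[4-(benzyloxy)-3-methoxyphenyl]methyl}-5-oxooxolan-3-yl]methyl}-3-methoxyphenyl]-3-[4-(benzyloxy)-3-methoxyphenyl]-3-hydroxypropanoic acid | COc1cc(C[C@H]2C(=O)OC[C@@H]2Cc2cc(OC)c(OCc3ccccc3)c([C@H](C(=O)O)[C@@H](O)c3ccc(OCc4ccccc4)c(OC)c3)c2)ccc1OCc1ccccc1
F6 | step 11 | (3R,4R)-4-{[4-(benzyloxy)-3-methoxy-5-(prop-2-en-1-yl)phenyl]methyl}-3-{[4-(benzyloxy)-3-methoxyphenyl]methyl}oxolan-2-one | COc1cc(C[C@H]2C(=O)OC[C@@H]2Cc2cc(OC)c(OCc3ccccc3)c(CC=C)c2)ccc1OCc1ccccc1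
F7 | step 11 | 2-[2-(benzyloxy)-5-{[(3R,4R)-4-{[4-(benzyloxy)-3-methoxyphenyl]methyl}-5-oxooxolan-3-yl]methyl}-3-methoxyphenyl]acetaldehyde | COc1cc(C[C@H]2C(=O)OC[C@@H]2Cc2cc(OC)c(OCc3ccccc3)c(CC=O)c2)ccc1OCc1ccccc1
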